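The data are calculated with constants of no real substance; scatter was added.

- South-west lost D faster in its tail than south-east did: the slope of ln c_D was 1.19 h⁻¹ from 2.00 h to 3.00 h, against 0.624 h⁻¹ from 2.50 h to 4.00 h in south-east.

all flasks: D 0.65 M
- south-east: J 12 mM; run made earlier
- east: J 22 mM; run made earlier
- south-west: J 29 mM; run made earlier
- dusk: J 32 mM; time 5.0 h
- summer: J 15 mM; time 5.0 h

| run | time / h | G / % | D / % |
|---|---|---|---|
| south-east | 0.333 | 1.1 | 99.4 |
| south-east | 0.833 | 11.0 | 87.4 |
| south-east | 1.50 | 33.1 | 65.1 |
| south-east | 2.50 | 63.7 | 38.0 |
| south-east | 4.00 | 86.7 | 14.9 |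
| east | 0.250 | 1.5 | 99.8 |
| east | 0.500 | 8.1 | 93.6 |
| east | 1.00 | 28.6 | 71.5 |
| east | 2.00 | 70.5 | 31.8 |
| east | 4.00 | 94.5 | 2.5 |
| south-west | 0.667 | 17.7 | 83.9 |
| south-west | 1.33 | 53.6 | 47.1 |
| south-west | 2.00 | 77.0 | 22.3 |
| south-west | 3.00 | 90.5 | 6.8 |
| south-west | 4.00 | 96.0 | 0.3 |

(standard deviation of a reading: 1 percentage point)

- the average divides the monomer in chains by the number of chains begun, living and dead together
- the numbers in the tables scatter with a standard deviation of 1 percentage point
- what may be going on: Q + G -> L; D + Q -> E + G; D + E -> G + E; J -> Q
- the earlier runs do not show the number of chains; that part of a forecast is a guess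

- which of the two ends with the longer chains by the average number of monomer units in a chain (chains begun, living or dead) ("neither" if they lie within 10%) (dusk / summer / neither)
- average number of monomer units in a chain (chains begun, living or dead) at the end, dusk
- average number of monomer units in a chain (chains begun, living or dead) at the end, summer

- In the proposed step D + E → G + E, c_D falls in a pseudo-first-order way while c_E stands still, with a slope proportional to c_E. South-west's interval before its tail gave 1.12 h⁻¹, close to its tail value, so I froze c_E there.
- A straight line through those two runs gave 0.724 h⁻¹ for summer, the tail slope, and, extended beyond south-west's charge, 1.29 h⁻¹ for dusk.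
- My second way took the same slope from the share of D not found as G. South-east agreed, with 0.669 h⁻¹, but south-west parted, with 0.884 h⁻¹.
- The second way was the one that cheated. At 4.00 h, south-west's D and G together fell short of the charge by 3.7 percentage points, against a scatter of 1 point. At 3.00 h the share not found as G was 9.50% while D read 6.8%, a reading of a gap in the direction of the step Q + G → L, which takes G away without giving D. I therefore kept the slopes from D.
- The length is monomer in chains over chains begun, and the proposed steps end no chain. With equal monomer in chains assumed, summer's chains came out longer than dusk's by the slope ratio, 1.78. The absolute lengths stayed a guess.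
- The forecast named summer, with 48 (26 to 75) for dusk and 58 (43 to 90) for summer, holding that “The living-end count therefore saturates instead of following J.” Its ratio, 1.21, was smaller than mine.
- The flask gave 64.1 for summer and 39.0 for dusk, so summer ended longer. At 5.00 h, c_E stood at 0.00966 M in summer and 0.0162 M in dusk. Summer's length times its tail slope is 46.4 h⁻¹, and with equal monomer in chains assumed again, dividing that by dusk's slope gives 36.0 units for dusk.

    Q + G → L (k = 0.0900 M⁻¹ min⁻¹)
    D + Q → E + G (k = 0.120 M⁻¹ min⁻¹)
    D + E → G + E, rate k3*[E]*[D] (k = 1.40 M⁻¹ min⁻¹)
    J → Q (k = 0.0110 min⁻¹)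

- A neighbour of summer with 0.025 M of J has a tail slope on my line of 1.06 h⁻¹, so the same product gives 43.8 units. The computed flask gave 46.0.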